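Count in moles of reagent: one mole spent is the unit of this ledger.

the same everywhere: reagent 0.260 M (fed, over 80 min); time 5.0 h
- Wednesday's: substrate 0.050 M; the fed solution adds 1.0 times the starting volume
- Sunday's: substrate 0.10 M; the fed solution adds 1.0 times the starting volume
- Thursday's: substrate 0.20 M; the fed solution adds 1.0 times the starting volume
- Friday's: substrate 0.40 M; the fed solution adds 1.0 times the starting volume
- Saturday's: substrate 0.80 M; the fed solution adds 1.0 times the starting volume

    substrate + reagent ⇌ intermediate A (K1 = 2.8 M⁻¹, k1 = 0.0708 M⁻¹ s⁻¹)
    substrate + target → side product B (k2 = 0.00242 M⁻¹ s⁻¹)
    intermediate B → side product A (k3 = 0.00128 s⁻¹)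
    intermediate B → target (k4 = 0.00107 s⁻¹)
    reagent + intermediate A → intermediate B (k5 = 0.00119 M⁻¹ s⁻¹)

- percentages count the substrate that a species holds: one side product B counts as two
- every charge counts on the volume at the start, and the solution that is fed holds the whole dose
- "hardly changes" means that all values lie within two and a half points (for a concentration: within two and a half percent of the largest)
- run time (Wednesday's): 5.0 h

- [target] at the end for Wednesday's, Sunday's, Thursday's, Friday's, Saturday's, in this order
- how that number moves from the first to the last of them (falls all the way / rises, then falls / rises all the way / falls, then rises / hardly changes)

Here is my own ledger, as far as a hand can take it.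

1. Reagent is spent in pairs. One mole enters by step 1, one by step 5, and each pair makes one intermediate B.

2. Intermediate B has two exits, both first order in it. Divide the rate of step 4 by the sum of both rates, and its concentration and time drop out. With these constants, 45.5% of intermediate B leaves as target: this is the target share. The ratio of the two exits, 0.836, is the selectivity factor.

3. So one mole of reagent spent to the end gives 0.228 mole of target and 0.272 mole of side product A. At two reagent per product that makes 1.00 mole, and the books close.

4. How far can the pairs go? At two reagent per substrate, the reagent charge on Wednesday's is 2.60 times the need of the substrate charge, but on Saturday's 0.163 times, less than the need, so on Saturday's reagent is the limiting reagent.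

5. The target entry doesn't stay whole. Step 2 removes target with no reagent, and its half-life, substrate as charged, is 1.6 h on Wednesday's, shorter than the run of 5.0 h. On Saturday's it is 0.0995 h.

6. Each side product B is a dead target, and it counts two in the percentages. So target left plus half of side product B's figure is the target ever made, and that should stand to side product A as the selectivity factor.

By hand I stop there: I commit to a rise, then a fall, and to no row.

The forecast gave 0.0032 M, 0.004 M, 0.0035 M, 0.0021 M and 8.000 × 10⁻⁴ M, so rises, then falls, holding that above about 0.1 M “the substrate consumes target faster than it forms”.

The flask gives 0.00335 M, 0.00428 M, 0.00363 M, 0.00181 M and 7.20 × 10⁻⁴ M, so rises, then falls, and on Saturday's 80.4% of the substrate still stands at the end. Now use the selectivity factor. On Wednesday's, side product A at 20.9% after 5.00 h calls for 17.5% of target ever made, and target 13.4% plus half of side product B's 8.12% gives 17.5%. On Saturday's, side product A at 4.68% calls for 3.91%, and target 0.180% plus half of side product B's 7.47% gives 3.92%.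

The constants used here are made up; the rest is arithmetic.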